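I read the ends of the runs first.

in all of them: D 200 mM (held)

| run | Q | remark | time |
|---|---|---|---|
| Saturday's | 0.75 M | run made earlier |  |
| Thursday's | 1.1 M | run made earlier |  |
| flask | 1.5 M |  | 10 min |

| run | time / min | J / % | Z / % |
|---|---|---|---|
| Saturday's | 0.833 | 7.4 | 2.1 |
| Saturday's | 1.50 | 29.0 | 8.0 |
| Saturday's | 3.00 | 70.4 | 24.7 |
| Saturday's | 5.00 | 73.6 | 26.2 |
| Saturday's | 10.0 | 74.2 | 26.4 |
| Thursday's | 0.833 | 11.6 | 2.7 |
| Thursday's | 2.50 | 71.3 | 24.1 |
| Thursday's | 5.00 | 74.1 | 26.2 |
| Thursday's | 8.00 | 73.6 | 27.0 |
| Thursday's | 10.0 | 73.4 | 25.4 |

(each reading ± 0.5 percentage points)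

- the earlier runs were read with a standard deviation of 0.5 percentage points
- at the start none of D is in solution
- the reaction counts as stopped when no species that holds the Q changes by six tenths of a point or more over the second half of the time

- the state of affairs at 10 min: stopped, and by what, or still going (it is still moving / forward and back rates have come level / all of Q has reacted)
- the J standing at 10 min, as a percentage of the Q charged
- the Z standing at 10 min, as a percentage of the Q charged

On the flat part of each run the readings of J and Z add up to about the charge, for instance 100.6% in Saturday's run at 10.0 min and 100.3% in Thursday's at 5.00 min, so a late reading comes down to two amounts and how they divide the charge. Saturday's flat readings give a [Z]/[J] of 0.356 and Thursday's give 0.355, although their charges of Q differ, and pooled they give 0.356, which I freeze as the standing ratio, [Z]/[J] on the flat part of a run. Time enters as a condition, since Thursday's run is flat by 5.00 min and the asked 10 min is twice that. If the flask with 1.5 M of Q reaches the flat part and keeps this ratio, I reckon J at 73.8% and Z at 26.2%.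

The forecast says all of Q has reacted, with J at 73.7% (72.5% to 75%) and Z at 26.3% (25.2% to 27.5%), on the ground that “the endpoint doesn't shift with Q”.

In the flask at 10 min, all of Q has reacted: Q stands at 0%, J at 73.5% and Z at 26.5%.

    D ⇌ E, rate k1*(csat - [E]) (kL = 0.208 s⁻¹)
    Q + E + J → 2 J (k = 0.351 L² mol⁻² s⁻¹)
    J ⇌ Z (K = 0.360, k = 0.0281 s⁻¹)
    Q + E → J (k = 0.00385 L mol⁻¹ s⁻¹)

The flask's standing ratio comes out at 0.361, and the neighbour flask with 0.60 M of Q, for which the frozen ratio again gives 73.8% of J, stands at 73.5% J and 26.5% Z. In the flask the flat part is a balance, thermodynamic control of the split, and the relaxation half-life of J and Z by their own step, both ways together, is 0.109 min, far shorter than the 10 min. J survives in the flask because of the backward run from Z to J: with that run taken away, J at 10 min falls from 73.5% to 0.116%.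

(The data were computed with constants of no real substance; noise was put on by code.)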